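## Structural features

The target is the (E)-caffeate of a trichodiene-type sesquiterpene alcohol. A 1-methyl-2-methylidenecyclopentane (C1–C5, exocyclic CH2 on C1) is joined by the single bond C5–C6 to a cyclohexene (C6–C11, C8=C9 trisubstituted with a methyl on C9), and the allylic carbon C10 carries the ester oxygen. C5 and C6 are both fully substituted, each bears a methyl group, and they are direct neighbours across a freely rotating bond. The third stereocentre, C10, is 1,3 to C6 in the six-membered ring, with its oxygen trans to the C6 methyl and cis to the cyclopentyl group (5S,6S,10S). The fragile parts are the exocyclic 1,1-disubstituted alkene next to a quaternary carbon (acid moves it into the ring or starts 1,2-shifts), the secondary allylic ester (ionisation, elimination, hydrolysis), the enoate, and the oxidation- and base-sensitive catechol. The real difficulty is C6: a quaternary stereocentre has to be created beside the quaternary C5, where crowding is greatest and where C5 gives no dependable 1,2-induction because no ring fixes the two centres relative to each other. The plan uses the six-membered ring instead: because the C6 methyl and the C10 oxygen are 1,3-related, a hydroxyl on C10 of a cyclohexenol with a C6=C11 double bond can deliver a one-carbon unit to C6 on its own face. The methyl arrives masked as a cyclopropane CH2 bridging C6 and C11, and the C10 oxygen, needed anyway for the ester, is reset afterwards.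

## Logic of the disconnections

24 ⇒ 23. The two aryl O–Si bonds are formed in the retrosynthetic sense. A free catechol would compete as a nucleophile and oxidise during acylation, so it is masked. The end game becomes one mild deprotection, which must leave the allylic cinnamate and the exocyclic alkene untouched.

23 ⇒ 19 + 22. The acyl C–O bond of the ester at C10 is cut. It is the only heteroatom link between the terpenoid and the aromatic acid, so the plan becomes convergent. The forward acylation has to take place at oxygen, without ionisation at C10, so that the configuration is retained.

22 ⇒ 20. The two phenolic O–Si bonds are removed; the carboxyl group stays free. The forward step must silylate both phenols and release the acid again.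

19 ⇒ 18. The C10–H bond is cut. The oxygen had to sit on the other face of the ring earlier, so C10 must be re-created from a carbonyl group with its configuration chosen by the reducing agent. 18 has one stereocentre fewer and is an α-methyl enone. The hydride has to enter from the face of the C6 methyl, against the likely bias of the substrate.

18 ⇒ 17 ⇒ 16. The C8=C9 double bond is saturated in the retrosynthetic sense (H added to C8 and C9). A saturated ketone is simpler and comes directly out of the cyclopropane opening. The forward sequence needs enolisation toward C9 and a dehydrogenation that spares the exocyclic alkene. C6 is quaternary, so desaturation on the other side of the carbonyl is impossible.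

16 ⇒ 15. The C6 methyl carbon is reconnected to C11. A quaternary methyl β to a ketone is the retron of the reductive opening of a conjugated cyclopropyl ketone. The quaternary-centre problem thereby becomes a cyclopropanation problem. The forward step must break the external cyclopropane bond C11–CH2 and not the ring-fusion bond C11–C6.

15 ⇒ 14. The C9–CH3 bond is cut. In 14 the carbon C9 is the only position that can be enolised, because the other α-carbon is a cyclopropane bridgehead. The methyl is therefore placed here and not after ring opening, when two α-methylene groups would compete. The demand is clean mono-alkylation.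

14 ⇒ 13. The C10 carbonyl is traced back to the carbinol. The hydroxyl is the control element of the key step and is oxidised once it has done its work. The oxidant must be non-acidic because 13 is a cyclopropyl carbinol.

13 ⇒ 12. The bonds C6–CH2 and C11–CH2 are cut (key disconnection). This removes a ring and two stereocentres and leaves an alkene whose faces are distinguished only by the C10 hydroxyl. The forward step must deliver CH2 syn to that hydroxyl and must not touch the exocyclic C1=CH2.

12 ⇒ 11. The C10–H bond is cut. The carbinol configuration, which later fixes C6, is thereby put in the hands of a chiral reducing agent and made independent of C5. The forward step needs catalyst-controlled 1,2-reduction of a β-substituted cyclohexenone.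

11 ⇒ 9 ⇒ 8. No C–C bond is cut. The 3-substituted cyclohexenone is recognised as the hydrolysed and conjugated form of a 1-methoxycyclohexa-1,4-diene, and this as a reduced meta-substituted anisole. The six-membered ring is thus bought as an arene, and the C5–C6 bond becomes an aryl–C(sp3) bond. Reduction and hydrolysis must spare the acid-sensitive exocyclic alkene.

8 ⇒ 7. The C1=CH2 bond is cut. The ketone is needed one step earlier as the activating group for arylation. The forward step is the methylenation of a ketone flanked by a quaternary carbon.

7 ⇒ 5 ⇒ 3 + 4. The C5–C6 bond (aryl–C) is cut. It is the only bond between the two rings, and enolate arylation forms it together with the C5 stereocentre under ligand control. Two commercial fragments result. The arylation must occur only at the methyl-bearing α-carbon, which requires a removable blocking group on the other side, and it must be enantioselective.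

3 ⇒ 1. The exocyclic C=C of the blocking group and its C–N bond are removed. This leaves the commercial ketone 1. Formylation has to go to the CH2 flank only.

## Other disconnections considered

Alternative 1: ring-rearrangement metathesis. The cut goes through two alkenes, C8=C9 of the target and a C2=C3 double bond introduced formally into the five-membered ring. Both are traced back to one cyclohexenone, A2, whose ring alkene is C2=C8 and which carries an allyl group on C5 and a 2-silyloxy-3-methylbut-3-enyl chain on C6. In the forward step a ruthenium alkylidene generated at the allyl terminus opens the enone alkene and closes the cyclopentenone. The carbene left on C8 then closes onto the isopropenyl group, the two terminal CH2 groups are lost, and the product is the cyclopentenone silyl ether A1.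
- In its favour: the six-membered ring arrives complete, with the C9 methyl, the C8=C9 alkene and the C10 oxygen in final form. The methylation, dehydrogenation and second carbonyl reduction of the chosen plan are not needed. On end-game economy it is the better plan, and it is catalytic.
- Against it: C5 and C6 must already be present with the right relative configuration in A2. The central problem is therefore not solved by the key step but moved back to successive enolate alkylations on a crowded ring without any internal control element. C10 would also have to be set in an open chain.
- Mechanism: opening an unstrained, electron-poor cyclohexenone alkene has little driving force, and direct ring closure between the allyl and isopropenyl groups to a seven-membered ring competes. The chosen cyclopropanation is a single concerted, directed event of a well-known type.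
- After A1: conjugate reduction, methylenation of a very hindered ketone and desilylation are still needed to reach 19.
- Step economy: probably similar, since what is saved at the end is spent on A2.
- Structure: the chosen plan relays C6 from a ring carbinol, whereas here C6 rests on substrate control.

Alternative 2: ester-tethered [2+2] photocycloaddition. In the retrosynthetic sense C11 is reconnected to C1 and the exocyclic methylene carbon is raised to a carboxyl group bound to the C10 oxygen. This gives the tetracyclic cyclobutane lactone A3, which comes from the allylic ester A4 (a 3-methylcyclohexenyl ester of a 2-methylcyclopentenecarboxylic acid). In the forward step sensitised irradiation joins C1 to C11 and C5 to C6.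
- In its favour: the inter-ring bond C5–C6 and both quaternary stereocentres are made in one operation from two small fragments. On this point it is conceptually stronger than the chosen plan, which creates C5 and C6 in separate steps far apart.
- Also in its favour: the tether places the C10 oxygen on its final face relative to C6, so no inversion of that centre would be required. That is likewise an advantage.
- Against it: ester tethers prefer the extended conformation in which the two alkenes cannot meet, and unsaturated esters are poor triplet acceptors. A tetrasubstituted and a trisubstituted alkene would have to form two adjacent quaternary carbons in a four-membered ring. The tether does not decide between the anti and the syn arrangement of the two outer rings, and only the anti one gives the right C5/C6 relation.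
- After A3: the cyclobutane must be cleaved reductively at C1–C11 and not at C1–C5 (both are α,β to the carbonyl), and the carboxyl carbon must be turned into the methylene. The six-membered ring is saturated and lacks the C9 methyl, so oxidation at C10, methylation, dehydrogenation and reduction are needed as in the chosen plan. The stereochemical gain at C10 is thereby lost.
- Comparison: on structure it is more ambitious, on mechanism less predictable, and on step count not shorter.

Alternative 3: enzymatic cyclisation and allylic oxidation. The whole hydrocarbon skeleton is cut at C6–C7 and C1–C5 and at the bonds to the two migrated methyl groups. The hydrocarbon A5 (trichodiene) is traced to the acyclic diphosphate A6 and the cyclase that converts it. In the forward step the enzyme ionises A6, closes both rings, shifts one hydride and two methyl groups and ends by deprotonation to the exocyclic alkene. Allylic oxidation at C10 would then lead to 19, and steps 16 and 17 would follow.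
- In its favour: it is by far the shortest route, and the enzyme sets C5 and C6 with complete absolute control. In step economy and in control of the vicinal quaternary centres it is better than the chosen plan. The usual preference of selenium dioxide for the ring CH2 at the more substituted end of a trisubstituted alkene points to C10.
- Against it: it depends on producing a recombinant cyclase and on the diphosphate A6, with a volatile hydrocarbon product from dilute aqueous medium. It is not a construction from ordinary commercial chemicals.
- Oxidation of A5: four allylic sites compete (C10, C7, the C9 methyl, and C2 beside the exocyclic alkene), and the configuration at C10 is uncontrolled. Oxidation to 18 followed by step 14 would probably be needed.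
- Comparison: on structure and step count it is superior. On mechanism it replaces chemical design by enzyme specificity, and its weak point is the same late C10 problem as in the chosen plan.

Key step: step 8

Assumption: the sense of induction in steps 7 and 14 is assigned with the usual oxazaborolidine model (the alkenyl flank of the carbonyl counts as the larger group); if a test run showed the opposite sense, the enantiomeric catalyst would be used and nothing else would change.
Assumption: 15 and 16 are carried as mixtures of epimers at the methyl-bearing carbon α to the carbonyl, because that carbon becomes trigonal in 17.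

## Route

Step 1
Reactants: 1 2-methylcyclopentan-1-one (racemic)
Product: 3 (E)-2-methyl-5-[(N-methylanilino)methylidene]cyclopentan-1-one, via hydroxymethylidene ketone 2 (not isolated)
Conditions: NaH, HCO2Et, THF, 0 °C → rt; then AcOH, PhNHMe, rt → 50 °C
Reagents that add atoms: ethyl formate, CCOC=O; N-methylaniline, CNc1ccccc1
Why: Crossed Claisen formylation is reversible and ends at the CH2 flank, the only position that gives a stabilised β-dicarbonyl enolate; condensation with the secondary amine then gives a vinylogous amide that blocks this flank, so that only the methyl-bearing carbon can be arylated; no stereocentre is set, and the racemic centre is erased as the enolate in step 2.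

Step 2
Reactants: 3 (E)-2-methyl-5-[(N-methylanilino)methylidene]cyclopentan-1-one; 4 3-bromoanisole
Product: 5 (2R,5E)-2-(3-methoxyphenyl)-2-methyl-5-[(N-methylanilino)methylidene]cyclopentan-1-one
Conditions: Pd2(dba)3 (cat.), enantiopure 2-(dialkylphosphino)-1,1'-binaphthyl ligand (enantiomer that gives the 2R ketone), NaOt-Bu, PhMe, rt → 50 °C
Reagents that add atoms: none
Why: Palladium-catalysed asymmetric α-arylation of a ketone enolate (oxidative addition of the aryl bromide, enolate binding, C–C reductive elimination); the quaternary centre (the later C5) is set by the chiral ligand on palladium, and α'-blocked 2-methylcyclopentanones with meta-substituted aryl bromides are an established substrate class for this reaction.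

Step 3
Reactants: 5 (2R,5E)-2-(3-methoxyphenyl)-2-methyl-5-[(N-methylanilino)methylidene]cyclopentan-1-one
Product: 7 (R)-2-(3-methoxyphenyl)-2-methylcyclopentan-1-one, via arylated hydroxymethylidene ketone 6 (not isolated)
Conditions: 1 M HCl, THF, rt; then 1 M NaOH, rt → 40 °C
Reagents that add atoms: none
Why: Acid hydrolysis of the vinylogous amide releases the amine, and hydroxide then removes the formyl group by retro-Claisen cleavage; the quaternary centre has no α-hydrogen and cannot epimerise.

Step 4
Reactants: 7 (R)-2-(3-methoxyphenyl)-2-methylcyclopentan-1-one
Product: 8 1-methoxy-3-[(1S)-1-methyl-2-methylidenecyclopentyl]benzene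
Conditions: Ph3PCH3Br, KOt-Bu, PhMe, 90 °C
Reagents that add atoms: methyltriphenylphosphonium bromide, C[P+](c1ccccc1)(c1ccccc1)c1ccccc1.[Br-]
Why: Wittig methylenation with the unstabilised ylide in hot toluene, conditions suited to ketones flanked by a quaternary carbon; the descriptor changes from R to S only because the CIP priorities change, the centre itself is untouched.

Step 5
Reactants: 8 1-methoxy-3-[(1S)-1-methyl-2-methylidenecyclopentyl]benzene
Product: 9 1-methoxy-5-[(1S)-1-methyl-2-methylidenecyclopentyl]cyclohexa-1,4-diene
Conditions: Li, NH3(l), THF, t-BuOH, −78 → −33 °C; then MeOH
Reagents that add atoms: none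
Why: Birch reduction of a meta-alkylanisole protonates the two unsubstituted positions para to each other and leaves methoxy and alkyl on the remaining double bonds; the isolated 1,1-disubstituted alkene is not reduced by dissolving metal.

Step 6
Reactants: 9 1-methoxy-5-[(1S)-1-methyl-2-methylidenecyclopentyl]cyclohexa-1,4-diene
Product: 11 3-[(1S)-1-methyl-2-methylidenecyclopentyl]cyclohex-2-en-1-one, via deconjugated cyclohex-3-enone 10 (not isolated)
Conditions: (CO2H)2, THF/H2O, rt; then DBU (cat.), CH2Cl2, rt
Reagents that add atoms: water, O
Why: A weak acid hydrolyses the enol ether without protonating the exocyclic alkene (strong acid would risk alkene migration or 1,2-shifts at the quaternary carbon), and base-catalysed enolisation then moves the β,γ-double bond into conjugation, which gives the more stable β,β-disubstituted enone.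

Step 7
Reactants: 11 3-[(1S)-1-methyl-2-methylidenecyclopentyl]cyclohex-2-en-1-one
Product: 12 (1S)-3-[(1S)-1-methyl-2-methylidenecyclopentyl]cyclohex-2-en-1-ol
Conditions: (R)-Me-CBS (0.2 equiv), catecholborane, PhMe, −78 °C
Reagents that add atoms: none
Why: Corey–Bakshi–Shibata reduction: the ketone binds to the catalyst boron with the alkenyl flank (which bears the tertiary alkyl group) as the larger group, and hydride is delivered from the coordinated borane to one face, which should give the (S)-carbinol under catalyst control with C5 too remote to interfere; catecholborane at −78 °C neither hydroborates the exocyclic alkene nor reduces the s-trans enone in conjugate fashion.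

Step 8
Reactants: 12 (1S)-3-[(1S)-1-methyl-2-methylidenecyclopentyl]cyclohex-2-en-1-ol
Product: 13 (1R,2S,6R)-6-[(1S)-1-methyl-2-methylidenecyclopentyl]bicyclo[4.1.0]heptan-2-ol
Conditions: Sm (5 equiv), HgCl2 (0.5 equiv), ClCH2I (5 equiv), THF, −78 °C → rt
Reagents that add atoms: chloroiodomethane, ClCI
Why: Amalgamated samarium inserts into the C–I bond of chloroiodomethane to give a samarium carbenoid, and the C10 hydroxyl of 12 becomes a samarium alkoxide that holds this carbenoid. From the complex CH2 is transferred to C6=C11 through a concerted butterfly transition state, so that the bonds C6–CH2 and C11–CH2 form together on the face that carries the oxygen. The closest known reaction type is the hydroxyl-directed Simmons–Smith cyclopropanation of cyclohex-2-enols in its samarium version. The three-membered ring is closed by concerted [2+1] methylene transfer, not by a stepwise ring closure, and this necessarily gives the cis-fused bicyclo[4.1.0]heptane. Both new stereocentres, C6 and C11 (target numbering), are set by the (S)-carbinol centre made in step 7 through syn delivery, and C5 has no part in the choice. Two selectivities are needed: facial selectivity at C6=C11, secured by the metal alkoxide tether, and site selectivity against the exocyclic C1=CH2, secured because the samarium carbenoid transfers CH2 only to alkenes with a neighbouring hydroxyl. The alkene is trisubstituted and electron-rich, which should offset the steric load of the quaternary substituent on C6, and an excess of reagent is planned for the same reason.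

Step 9
Reactants: 13 (1R,2S,6R)-6-[(1S)-1-methyl-2-methylidenecyclopentyl]bicyclo[4.1.0]heptan-2-ol
Product: 14 (1R,6R)-6-[(1S)-1-methyl-2-methylidenecyclopentyl]bicyclo[4.1.0]heptan-2-one
Conditions: TPAP (5 mol %), NMO, 4 Å MS, CH2Cl2, rt
Reagents that add atoms: none
Why: Ley–Griffith oxidation under neutral conditions avoids cyclopropylcarbinyl cation rearrangements and leaves the alkene alone; the carbinol centre has done its work and is removed.

Step 10
Reactants: 14 (1R,6R)-6-[(1S)-1-methyl-2-methylidenecyclopentyl]bicyclo[4.1.0]heptan-2-one
Product: 15 (1R,6R)-3-methyl-6-[(1S)-1-methyl-2-methylidenecyclopentyl]bicyclo[4.1.0]heptan-2-one (mixture of C3 epimers)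
Conditions: LDA, THF, −78 °C; MeI, −78 → −20 °C
Reagents that add atoms: iodomethane, CI
Why: Enolate alkylation that is regiospecific by structure: the other α-carbon is a cyclopropane bridgehead whose enolate would be a strained alkylidenecyclopropane, so only C3 (C9 of the target) can be deprotonated; the new centre is not controlled and need not be, since it becomes trigonal in step 12.

Step 11
Reactants: 15 (1R,6R)-3-methyl-6-[(1S)-1-methyl-2-methylidenecyclopentyl]bicyclo[4.1.0]heptan-2-one
Product: 16 (5S)-2,5-dimethyl-5-[(1S)-1-methyl-2-methylidenecyclopentyl]cyclohexan-1-one (mixture of C2 epimers)
Conditions: Li (2.5 equiv), NH3(l), THF, t-BuOH (1 equiv), −78 °C; then NH4Cl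
Reagents that add atoms: none
Why: Dissolving-metal reductive cleavage of a conjugated cyclopropyl ketone: the ketyl radical anion breaks the cyclopropane bond that overlaps best with the carbonyl π system, which in a bicyclo[4.1.0]heptan-2-one is the external bond (C11–CH2 of the target), so the CH2 stays on C6 as the angular methyl and the enolate is protonated on work-up; C6 keeps its configuration (the descriptor changes from R to S only through CIP priorities) and the isolated alkene is inert.

Step 12
Reactants: 16 (5S)-2,5-dimethyl-5-[(1S)-1-methyl-2-methylidenecyclopentyl]cyclohexan-1-one
Product: 17 trimethyl({(5S)-2,5-dimethyl-5-[(1S)-1-methyl-2-methylidenecyclopentyl]cyclohex-1-en-1-yl}oxy)silane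
Conditions: TMSCl, NaI, Et3N, MeCN, rt
Reagents that add atoms: chlorotrimethylsilane, C[Si](C)(C)Cl
Why: Silylation under equilibrating conditions (iodotrimethylsilane formed in the flask) gives the more substituted, tetrasubstituted enol ether toward the methyl-bearing carbon, and both epimers of 16 converge on it; any enol ether on the other side could not be dehydrogenated because the next carbon is quaternary and would simply return 16.

Step 13
Reactants: 17 trimethyl({(5S)-2,5-dimethyl-5-[(1S)-1-methyl-2-methylidenecyclopentyl]cyclohex-1-en-1-yl}oxy)silane
Product: 18 (5S)-2,5-dimethyl-5-[(1S)-1-methyl-2-methylidenecyclopentyl]cyclohex-2-en-1-one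
Conditions: Pd(OAc)2 (1.05 equiv), MeCN, rt
Reagents that add atoms: none
Why: Saegusa–Ito oxidation: the silyl enol ether is converted into a palladium enolate, and β-hydride elimination from the ring CH2 gives the conjugated endocyclic enone; no stereocentre is formed, and the electron-rich enol ether should engage Pd(II) far faster than the isolated alkene.

Step 14
Reactants: 18 (5S)-2,5-dimethyl-5-[(1S)-1-methyl-2-methylidenecyclopentyl]cyclohex-2-en-1-one
Product: 19 (1S,5S)-2,5-dimethyl-5-[(1S)-1-methyl-2-methylidenecyclopentyl]cyclohex-2-en-1-ol
Conditions: (R)-Me-CBS (0.5–1.0 equiv), catecholborane, PhMe, −78 °C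
Reagents that add atoms: none
Why: Corey–Bakshi–Shibata reduction of an α-methyl cyclic enone, the substrate class in which the α-branched alkenyl flank is most clearly the larger group; the (R)-catalyst should deliver hydride to the face of the C6 methyl (target numbering) and give the (S)-carbinol, with oxygen trans to that methyl and cis to the cyclopentyl group, which requires catalyst control to override the substrate's preference for attack anti to the pseudoaxial methyl.

Step 15
Reactants: 20 caffeic acid
Product: 22 (E)-3-[3,4-bis(tert-butyldimethylsilyloxy)phenyl]prop-2-enoic acid, via tris-silyl caffeate 21 (not isolated)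
Conditions: TBSCl (3.5 equiv), imidazole, DMF, rt; then AcOH/THF/H2O, rt
Reagents that add atoms: tert-butyldimethylsilyl chloride, CC(C)(C)[Si](C)(C)Cl
Why: Exhaustive silylation followed by selective hydrolysis of the silyl ester, which is far more labile than the two aryl silyl ethers; the alkene geometry is not touched.

Step 16
Reactants: 19 (1S,5S)-2,5-dimethyl-5-[(1S)-1-methyl-2-methylidenecyclopentyl]cyclohex-2-en-1-ol; 22 (E)-3-[3,4-bis(tert-butyldimethylsilyloxy)phenyl]prop-2-enoic acid
Product: 23 (1S,5S)-2,5-dimethyl-5-[(1S)-1-methyl-2-methylidenecyclopentyl]cyclohex-2-en-1-yl (2E)-3-[3,4-bis(tert-butyldimethylsilyloxy)phenyl]prop-2-enoate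
Conditions: EDC·HCl, DMAP, CH2Cl2, 0 °C → rt
Reagents that add atoms: none
Why: Steglich esterification: the acid is activated as the O-acylisourea and acylpyridinium and the alcohol attacks through oxygen, so the C10–O bond is never broken and the configuration is retained; the near-neutral conditions avoid allylic ionisation and protonation of the exocyclic alkene.

Step 17
Reactants: 23 (1S,5S)-2,5-dimethyl-5-[(1S)-1-methyl-2-methylidenecyclopentyl]cyclohex-2-en-1-yl (2E)-3-[3,4-bis(tert-butyldimethylsilyloxy)phenyl]prop-2-enoate
Product: 24 (1S,5S)-2,5-dimethyl-5-[(1S)-1-methyl-2-methylidenecyclopentyl]cyclohex-2-en-1-yl (2E)-3-(3,4-dihydroxyphenyl)prop-2-enoate (CNP0268865.1)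
Conditions: TBAF, AcOH (1:1), THF, 0 °C
Reagents that add atoms: none
Why: Fluoride cleaves the aryl silyl ethers through pentacoordinate silicon; acetic acid protonates the phenoxides as they form, so the allylic ester is not cleaved and the catechol is not exposed to base and air.

## Compound list

1 | 2-methylcyclopentan-1-one (racemic) | CC1CCCC1=O | starting material
2 | 2-(hydroxymethylidene)-5-methylcyclopentan-1-one | CC1CCC(=CO)C1=O | intermediate (not isolated)
3 | (E)-2-methyl-5-[(N-methylanilino)methylidene]cyclopentan-1-one | CC1CC/C(=C\N(C)c2ccccc2)C1=O | intermediate
4 | 3-bromoanisole | COc1cccc(Br)c1 | starting material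
5 | (2R,5E)-2-(3-methoxyphenyl)-2-methyl-5-[(N-methylanilino)methylidene]cyclopentan-1-one | O=C1/C(=C/N(C)c2ccccc2)CC[C@]1(C)c1cccc(OC)c1 | intermediate
6 | (R)-5-(hydroxymethylidene)-2-(3-methoxyphenyl)-2-methylcyclopentan-1-one | O=C1C(=CO)CC[C@]1(C)c1cccc(OC)c1 | intermediate (not isolated)
7 | (R)-2-(3-methoxyphenyl)-2-methylcyclopentan-1-one | O=C1CCC[C@]1(C)c1cccc(OC)c1 | intermediate
8 | 1-methoxy-3-[(1S)-1-methyl-2-methylidenecyclopentyl]benzene | C=C1CCC[C@]1(C)c1cccc(OC)c1 | intermediate
9 | 1-methoxy-5-[(1S)-1-methyl-2-methylidenecyclopentyl]cyclohexa-1,4-diene | C=C1CCC[C@]1(C)C1=CCC=C(OC)C1 | intermediate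
10 | 3-[(1S)-1-methyl-2-methylidenecyclopentyl]cyclohex-3-en-1-one | C=C1CCC[C@]1(C)C1=CCCC(=O)C1 | intermediate (not isolated)
11 | 3-[(1S)-1-methyl-2-methylidenecyclopentyl]cyclohex-2-en-1-one | C=C1CCC[C@]1(C)C1=CC(=O)CCC1 | intermediate
12 | (1S)-3-[(1S)-1-methyl-2-methylidenecyclopentyl]cyclohex-2-en-1-ol | C=C1CCC[C@]1(C)C1=C[C@@H](O)CCC1 | intermediate (key-step precursor)
13 | (1R,2S,6R)-6-[(1S)-1-methyl-2-methylidenecyclopentyl]bicyclo[4.1.0]heptan-2-ol | C=C1CCC[C@]1(C)[C@]12C[C@H]1[C@@H](O)CCC2 | intermediate (key-step product)
14 | (1R,6R)-6-[(1S)-1-methyl-2-methylidenecyclopentyl]bicyclo[4.1.0]heptan-2-one | C=C1CCC[C@]1(C)[C@]12C[C@H]1C(=O)CCC2 | intermediate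
15 | (1R,6R)-3-methyl-6-[(1S)-1-methyl-2-methylidenecyclopentyl]bicyclo[4.1.0]heptan-2-one (C3 epimers) | C=C1CCC[C@]1(C)[C@]12C[C@H]1C(=O)C(C)CC2 | intermediate
16 | (5S)-2,5-dimethyl-5-[(1S)-1-methyl-2-methylidenecyclopentyl]cyclohexan-1-one (C2 epimers) | C=C1CCC[C@]1(C)[C@@]1(C)CCC(C)C(=O)C1 | intermediate
17 | trimethyl({(5S)-2,5-dimethyl-5-[(1S)-1-methyl-2-methylidenecyclopentyl]cyclohex-1-en-1-yl}oxy)silane | C=C1CCC[C@]1(C)[C@@]1(C)CCC(C)=C(O[Si](C)(C)C)C1 | intermediate
18 | (5S)-2,5-dimethyl-5-[(1S)-1-methyl-2-methylidenecyclopentyl]cyclohex-2-en-1-one | C=C1CCC[C@]1(C)[C@@]1(C)CC=C(C)C(=O)C1 | intermediate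
19 | (1S,5S)-2,5-dimethyl-5-[(1S)-1-methyl-2-methylidenecyclopentyl]cyclohex-2-en-1-ol | C=C1CCC[C@]1(C)[C@@]1(C)CC=C(C)[C@@H](O)C1 | intermediate
20 | caffeic acid, (E)-3-(3,4-dihydroxyphenyl)prop-2-enoic acid | O=C(O)/C=C/c1ccc(O)c(O)c1 | starting material
21 | tert-butyldimethylsilyl (E)-3-[3,4-bis(tert-butyldimethylsilyloxy)phenyl]prop-2-enoate | CC(C)(C)[Si](C)(C)OC(=O)/C=C/c1ccc(O[Si](C)(C)C(C)(C)C)c(O[Si](C)(C)C(C)(C)C)c1 | intermediate (not isolated)
22 | (E)-3-[3,4-bis(tert-butyldimethylsilyloxy)phenyl]prop-2-enoic acid | O=C(O)/C=C/c1ccc(O[Si](C)(C)C(C)(C)C)c(O[Si](C)(C)C(C)(C)C)c1 | intermediate
23 | (1S,5S)-2,5-dimethyl-5-[(1S)-1-methyl-2-methylidenecyclopentyl]cyclohex-2-en-1-yl (2E)-3-[3,4-bis(tert-butyldimethylsilyloxy)phenyl]prop-2-enoate | C=C1CCC[C@]1(C)[C@@]1(C)CC=C(C)[C@@H](OC(=O)/C=C/c2ccc(O[Si](C)(C)C(C)(C)C)c(O[Si](C)(C)C(C)(C)C)c2)C1 | intermediate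
24 | (1S,5S)-2,5-dimethyl-5-[(1S)-1-methyl-2-methylidenecyclopentyl]cyclohex-2-en-1-yl (2E)-3-(3,4-dihydroxyphenyl)prop-2-enoate | C=C1CCC[C@]1(C)[C@@]1(C)CC=C(C)[C@@H](OC(=O)/C=C/c2ccc(O)c(O)c2)C1 | target

## Step count and least certain steps

Total: 17 steps. Longest linear sequence: 16 steps (steps 1–14, 16 and 17); step 15 prepares the acid component separately.

Step 8 (key step). The most likely failure is incomplete methylene transfer, because C6 of the alkene carries a fully substituted neighbour and the samarium carbenoid is bulky and short-lived. Forcing the reaction with a more reactive zinc carbenoid would risk loss of site selectivity toward the exocyclic alkene. The fallback uses a different bond-forming logic without a carbenoid; it sets out from 11 and returns at 14. Dimethylsulfoxonium methylide (Me3S(O)I, NaH, DMSO, rt → 50 °C) adds to the enone in conjugate fashion and closes the three-membered ring by displacement of the sulfoxide (Corey–Chaykovsky cyclopropanation). This gives 14 directly and makes steps 7–9 unnecessary. The price is that the face of C6=C11 is then chosen only by C5 across a rotating bond. The (1S,6S)-diastereomeric cyclopropyl ketone F1 must therefore be expected beside 14 and separated, with a sense and degree of selectivity that cannot be predicted with confidence. For this reason it is the reserve and not the plan.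

Step 14. The most likely failure is poor facial selectivity, because hydride has to pass the pseudoaxial ring methyl while the substrate prefers attack on the other face, a mismatched pairing for the catalyst. The fallback sets out from 18 and returns at 23. 18 is reduced in the sense the substrate favours, with (S)-Me-CBS and catecholborane (matched pairing) or with DIBAL-H at −78 °C, to the (1R,5S)-epimeric allylic alcohol F2. The ester is then formed with inversion by Mitsunobu reaction with 22 (PPh3, DIAD, PhMe, 0 °C): the carboxylate displaces the pseudoaxial oxyphosphonium group from the open face and gives 23 at the same step count. The same reaction can consume any epimer that step 14 forms beside 19, so that both carbinol epimers end in 23. The residual risks there are allylic transposition and elimination.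

Step 7. The most likely failure is modest facial discrimination. The enone has no α-substituent, so the two flanks of the carbonyl differ less than in 18, and C5 is too remote to help. Material of the wrong carbinol configuration would carry the wrong configuration at C6 after step 8. The fallback sets out from 11 and returns at 12. Luche reduction (NaBH4, CeCl3·7H2O, MeOH, −78 °C) gives 12 together with the (1R)-epimeric cyclohexenol F3 without selectivity. The two are diastereomers and are separated by chromatography, if necessary by HPLC. F3 is then inverted by Mitsunobu reaction with 4-nitrobenzoic acid (PPh3, DIAD, THF) to the (1S)-4-nitrobenzoate F4. Allylic transposition is excluded here because the far alkene carbon is fully substituted. Methanolysis (K2CO3, MeOH) releases 12.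

Step 13 (with step 12). The most likely failure is interference of palladium(II) with the exocyclic 1,1-disubstituted alkene (migration of the double bond into the five-membered ring through palladium hydride). β-Hydride loss from the methyl group instead of the ring, or incomplete regiocontrol in the enol ether formation, are further possibilities. The fallback sets out from 16 and returns at 18 without any new compound (F0). It is the direct dehydrogenation of the ketone with IBX (DMSO/fluorobenzene, 65–75 °C), a single-electron oxidation of the enol that needs neither the silyl enol ether nor a transition metal. The ring can be desaturated only toward the methyl-bearing side because the carbon on the other side is followed by a quaternary centre, and a second dehydrogenation is blocked for the same reason. If it works it also shortens the route by one step.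

Step 2. The most likely failure is insufficient enantioselectivity, since asymmetric induction in enolate arylation depends strongly on the aryl halide. Slow coupling at the tertiary enolate carbon is less likely. Part of the risk is absorbed by the route itself, because material from the minor enantiomer of 7 becomes a diastereomer after step 7. The fallback sets out from 7 of low enantiomeric purity (which could then be made with an achiral ligand) and returns at 7 as a single enantiomer. Reduction with (S)-Me-CBS and BH3·SMe2 (THF, 0 °C) is controlled by the catalyst at the carbonyl carbon for both enantiomers. The (R)-ketone should give (1R,2R)-2-(3-methoxyphenyl)-2-methylcyclopentan-1-ol F5, and the unwanted (S)-ketone should give the (1R,2S)-diastereomeric cyclopentanol F6. The cis and trans cyclopentanols are separated on silica, and oxidation of the first one (TPAP, NMO) returns 7. The cost is two extra steps and the loss of the unwanted enantiomer.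

## Further compounds

F1 | step 8 | (1S,6S)-6-[(1S)-1-methyl-2-methylidenecyclopentyl]bicyclo[4.1.0]heptan-2-one | C=C1CCC[C@]1(C)[C@@]12C[C@@H]1C(=O)CCC2
F2 | step 14 | (1R,5S)-2,5-dimethyl-5-[(1S)-1-methyl-2-methylidenecyclopentyl]cyclohex-2-en-1-ol | C=C1CCC[C@]1(C)[C@@]1(C)CC=C(C)[C@H](O)C1
F3 | step 7 | (1R)-3-[(1S)-1-methyl-2-methylidenecyclopentyl]cyclohex-2-en-1-ol | C=C1CCC[C@]1(C)C1=C[C@H](O)CCC1
F4 | step 7 | (1S)-3-[(1S)-1-methyl-2-methylidenecyclopentyl]cyclohex-2-en-1-yl 4-nitrobenzoate | C=C1CCC[C@]1(C)C1=C[C@@H](OC(=O)c2ccc(cc2)[N+](=O)[O-])CCC1
F0 | step 13 | none | none
F5 | step 2 | (1R,2R)-2-(3-methoxyphenyl)-2-methylcyclopentan-1-ol | O[C@@H]1CCC[C@]1(C)c1cccc(OC)c1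
F6 | step 2 | (1R,2S)-2-(3-methoxyphenyl)-2-methylcyclopentan-1-ol | O[C@@H]1CCC[C@@]1(C)c1cccc(OC)c1
A1 | alternative 1 | 5-[5-(tert-butyldimethylsilyloxy)-1,4-dimethylcyclohex-3-en-1-yl]-5-methylcyclopent-2-en-1-one (configuration as in 24) | O=C1C=CC[C@]1(C)[C@@]1(C)CC=C(C)[C@@H](O[Si](C)(C)C(C)(C)C)C1
A2 | alternative 1 | 6-allyl-5-[2-(tert-butyldimethylsilyloxy)-3-methylbut-3-en-1-yl]-5,6-dimethylcyclohex-2-en-1-one (configuration as in 24) | C=CC[C@@]1(C)C(=O)C=CC[C@@]1(C)C[C@H](O[Si](C)(C)C(C)(C)C)C(C)=C
A3 | alternative 2 | cis-anti-cis cyclobutane-fused tetracyclic γ-lactone | O=C1O[C@@H]2CCC[C@]3(C)[C@@]4(C)CCC[C@]14[C@H]23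
A4 | alternative 2 | (R)-3-methylcyclohex-2-en-1-yl 2-methylcyclopent-1-ene-1-carboxylate | CC1=C(CCC1)C(=O)O[C@H]1C=C(C)CCC1
A5 | alternative 3 | trichodiene | C=C1CCC[C@]1(C)[C@@]1(C)CC=C(C)CC1
A6 | alternative 3 | (2E,6E)-farnesyl diphosphate | CC(C)=CCC/C(C)=C/CC/C(C)=C/COP(=O)(O)OP(=O)(O)O
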